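Sunday's small charge reads 9.17% of its starting material at 5.6 h, less than the 50.0% its partner, the limiting reagent, allows.

| flask | starting material | partner | free catalyst | time |
|---|---|---|---|---|
| Monday's | 0.600 M | 0.480 M | 0.0600 M |  |
| Sunday's | 0.240 M | 0.120 M | 0.0600 M |  |
| Thursday's | 0.600 M | 0.480 M | 0.0900 M |  |
| Friday's | 0.600 M | 1.40 M | 0.0600 M |  |
| Wednesday's | 0.600 M | 0.480 M | 0.120 M | 5.6 h |

- Monday's run (time / h: [target] / M): 0.22: 0.093; 0.43: 0.114; 0.81: 0.137; 1.5: 0.163; 2.9: 0.158; 5.6: 0.161
- Sunday's run (time / h: [target] / M): 0.22: 0.002; 0.43: 0.007; 0.81: 0.029; 1.5: 0.023; 2.9: 0.021; 5.6: 0.022
- Thursday's run (time / h: [target] / M): 0.22: 0.107; 0.43: 0.144; 0.81: 0.161; 1.5: 0.164; 2.9: 0.187; 5.6: 0.186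
- Friday's run (time / h: [target] / M): 0.22: 0.148; 0.43: 0.218; 0.81: 0.274; 1.5: 0.288; 2.9: 0.311; 5.6: 0.328

(standard deviation of a reading: 0.006 M)

- Overall: starting material + partner -> target, with free catalyst as catalyst.
- Constant volume, constant temperature.
- Readings of a species count what is bound in complexes too.
- An order is taken over about fifteen percent of the charge, up and down.

1. apparent order in [free catalyst] of the starting rate, round the charge of the Monday's run (the rate where two percent of its starting material have turned into target)
2. apparent order in [partner] of the starting rate, round the charge of the Monday's run (the rate where two percent of its starting material have turned into target)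
3. target in the Wednesday's run at 5.6 h, as a share of the starting material charged

I read Monday's flask as a ladder of rates. On the fastest rung, up to 0.22 h, target appears at 0.705 /h as a share of the charge. On the next rung, up to 1.5 h, it appears at 0.0911 /h, which is slower. On the last rung the share reads 27.2% and then 26.8%, a difference inside a scatter of 1.00%, so these readings can't resolve any slow rise that may remain in Monday's flask.

The level of the late readings, which I call the plateau, is the number to reckon with. Monday's last two readings average 26.6%. Thursday's flask has the same starting material and partner with 1.50 times the free catalyst, and its last two average 31.1%, a rise smaller than the rise in catalyst. I take it that, at this starting material and partner, equal factors on the catalyst buy equal steps, which gives 7.7 percentage points. This is the doubling gain, the share of starting material added to the plateau by each doubling of the free catalyst charge.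

Wednesday's flask holds twice Monday's catalyst on the same starting material and partner, so I compute only the correction to Monday's plateau and commit to 34.3% at 5.6 h, give or take 1.3 points.

The forecast says 35%, with orders of 1.15 in free catalyst and 0.8 in partner. Its ground differs from mine: “catalyst must hold product in a fairly tight complex, which the reading counts as target”.

The simulation gives 33.7%, with orders of 1.0 and 0.71, so the forecast stands within the tolerance on all three.

    free catalyst + partner ⇌ catalyst-reagent complex, settled at all times (1.690 /M)
    catalyst-reagent complex + starting material → target + free catalyst (51.48 /M/h)
    2 starting material → homo dimer (2.826 /M/h)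
    2 free catalyst → 2 spent catalyst (86.40 /M/h)

Read from Monday to Wednesday, the doubling gain is 7.1 points, and scaled to Thursday's catalyst step it gives 30.8% against the 31.1% read there. In Wednesday's flask the target step runs while complex and starting material are both there. From the start, starting material goes to homo dimer with a first half-life of 0.295 h by that step alone, and the catalyst, complex counted and partner held at its charge, goes to spent catalyst with a first half-life of 0.158 h by that step alone, which is shorter than the other, and at 5.6 h target stands at 33.7%.

The runs were computed on assumed constants; scatter was added.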